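**Plan**

- Numbering: C1/C5 ring fusion (C1 next to C10, the =CH2 carbon), C2–C4 cyclopentene, C6 carbinol, C7 side-chain carbon, C8 ring CH2, C9 acetoxy carbon, C11–C15 side chain. In the seven-membered ring the run C9(O)–C8H2–C7(–C11) is exactly what a one-carbon radical expansion of a six-membered 2-(bromomethyl) β-keto ester leaves behind, with C11 as the ester carbon.
- Retrosynthetic cuts, in order: C14=C15 (cross-metathesis), C12–C13 (oxyallylstannane addition), C11–C12/C11–CH3 (isopropenyl group built on the C11 ester, then hydroboration), C8 out of the ring (C8–C9 and C7–C8, key step), C7–C9 (Dieckmann), C5–C6 (aldol), C1–C10 (Mukaiyama–Michael).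
- Forward: cyclopentenone → trans-2,3-disubstituted cyclopentanone → C4-methyl cyclopentene → six-membered β-keto ester ring → seven-membered ring by expansion → side chain grown from C11 → C10 methylene and C9 carbinol last.
- Stereochemistry: C1 from a catalyst-controlled Michael addition; C5 and C6 from C1 through an anti-selective boron aldol; C7 from hydrogen transfer anti to the C6 silyl ether; C11 from hydroboration under allylic-strain control; C12/C13 from Felkin-selective, syn-selective allylstannane addition; C9 from a CBS reduction.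

Key step: step 13

Remark: C10 is carried as a mixture of epimers in 5–14 and is drawn in one arrangement in 15–31; it becomes trigonal in step 24, so its configuration is immaterial. 17 is drawn as one C7 epimer for the same reason.

**Route**

Step 1
Reactants: 1 methyl 3-hydroxypropanoate
Product: 2 methyl 3-[(triisopropylsilyl)oxy]propanoate
Conditions: TIPSCl, imidazole, DMF, rt
Reagents that add atoms: chlorotriisopropylsilane, CC(C)[Si](Cl)(C(C)C)C(C)C
Why: Silylation of a primary alcohol with a silyl chloride and imidazole is routine and leaves the ester untouched.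

Step 2
Reactants: 2 methyl 3-[(triisopropylsilyl)oxy]propanoate
Product: 3 silyl ketene acetal 1-methoxy-1-(trimethylsilyloxy)-3-(triisopropylsilyloxy)prop-1-ene (E/Z mixture)
Conditions: LiN(i-Pr)2, Me3SiCl (in situ quench), THF, −78 °C
Reagents that add atoms: chlorotrimethylsilane, C[Si](C)(C)Cl
Why: Ester enolisation with internal silyl chloride quench (silyl ketene acetal formation) should trap the enolate on oxygen before the β-silyloxy group can be eliminated.

Step 3
Reactants: 3 silyl ketene acetal; 4 cyclopent-2-en-1-one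
Product: 5 methyl 2-[(1R)-3-(trimethylsilyloxy)cyclopent-2-en-1-yl]-3-(triisopropylsilyloxy)propanoate (C10 epimers)
Conditions: (R)-o-tolyl-CBS-oxazaborolidinium triflimide (20 mol %), Ph3PO (25 mol %), toluene, −20 °C
Reagents that add atoms: none
Why: In this catalytic enantioselective Mukaiyama–Michael addition the boron-bound enone is shielded on one face, so the catalyst sets C1 (the (R)-series is expected to give the (1R) adduct and the antipode is used if the sense proves opposite), and silyl transfer to the enolate oxygen keeps the enol ether regiodefined at C4–C5.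

Step 4
Reactants: 5 silyl enol ether; 6 3-[(tert-butyldimethylsilyl)oxy]propanal
Product: 8 trans-2,3-disubstituted cyclopentanone with anti C5/C6 aldol unit, via dibutylboron enolate 7 (not isolated)
Conditions: Bu2BOTf, CH2Cl2, −78 → 0 °C; then 6, −78 °C; pH 7 buffer, MeOH, H2O2, 0 °C
Reagents that add atoms: none
Why: Si-to-B exchange keeps the enolate at C4–C5, and the (E)-configured cyclic boron enolate should react through a closed Zimmerman–Traxler chair (boron aldol), which gives the anti C5/C6 relation and places the new chain trans to the C1 substituent because the aldehyde approaches the face away from it.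

Step 5
Reactants: 8 aldol adduct
Product: 9 C6 triisopropylsilyl ether of 8
Conditions: TIPSOTf, 2,6-lutidine, CH2Cl2, −78 → 0 °C
Reagents that add atoms: triisopropylsilyl triflate, CC(C)[Si](OS(=O)(=O)C(F)(F)F)(C(C)C)C(C)C
Why: Silyl triflate/lutidine silylation protects a hindered β-hydroxy ketone without retro-aldol or elimination, and TIPS is chosen to outlast the later acid and fluoride steps.

Step 6
Reactants: 9 silyl-protected cyclopentanone
Product: 10 C3=C4 enol triflate
Conditions: KN(SiMe3)2, THF, −78 °C; PhNTf2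
Reagents that add atoms: N-phenylbis(trifluoromethanesulfonimide), O=S(=O)(N(c1ccccc1)S(=O)(=O)C(F)(F)F)C(F)(F)F
Why: Kinetic deprotonation with a bulky amide should occur at the unhindered C3 methylene rather than at the tertiary C5–H or the ester α-H, and O-triflation of the enolate gives the enol triflate (standard enol triflate formation).

Step 7
Reactants: 10 enol triflate
Product: 11 C4-methyl cyclopentene
Conditions: MeZnCl, Pd(PPh3)4 (5 mol %), THF, 50 °C
Reagents that add atoms: methylzinc chloride, C[Zn]Cl
Why: Negishi coupling of an enol triflate installs the C4 methyl at the fixed C3=C4 position and tolerates the ester and silyl ethers.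

Step 8
Reactants: 11 C4-methyl cyclopentene
Product: 12 C11 primary alcohol
Conditions: camphorsulfonic acid (10 mol %), MeOH/CH2Cl2, 0 °C
Reagents that add atoms: none
Why: Acid-catalysed methanolysis removes a primary TBS ether much faster than primary or secondary TIPS ethers (selective desilylation).

Step 9
Reactants: 12 primary alcohol
Product: 13 C11 carboxylic acid
Conditions: TEMPO (20 mol %), PhI(OAc)2, MeCN/H2O, rt
Reagents that add atoms: water, O
Why: The oxoammonium oxidation takes a primary alcohol through the aldehyde hydrate to the acid and leaves the trisubstituted alkene and silyl ethers alone.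

Step 10
Reactants: 13 carboxylic acid
Product: 14 dimethyl diester (C9 and C11 esters)
Conditions: Me3SiCHN2, MeOH/toluene, 0 °C
Reagents that add atoms: (trimethylsilyl)diazomethane, C[Si](C)(C)C=[N+]=[N-]
Why: Diazoalkane esterification is neutral, so the β-silyloxy acid is methylated without elimination.

Step 11
Reactants: 14 diester
Product: 15 trans-fused bicyclic β-keto ester (C9 ketone, C7 CO2Me)
Conditions: LiN(SiMe3)2 (2.2 equiv), THF, −78 → −20 °C; AcOH
Reagents that add atoms: none
Why: In this Dieckmann condensation the unhindered C7 ester enolate attacks the C9 ester (6-exo-trig) and the product is drained as its stabilised enolate, whereas closure from C10 would leave no acidic proton and stays reversible; low temperature holds back β-elimination, and the ring fusion is trans because C1 and C5 were set trans.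

Step 12
Reactants: 15 β-keto ester; 16 dibromomethane
Product: 17 C7-bromomethyl β-keto ester
Conditions: NaH, THF/DMPU, 0 °C; CH2Br2 (10 equiv), 40 °C
Reagents that add atoms: none
Why: C-Alkylation of a β-keto ester sodium enolate with excess CH2Br2 stops at the monobromide, the established entry to 2-(bromomethyl) β-keto esters, and the C7 configuration is immaterial because C7 becomes a radical centre in step 13.

Step 13
Reactants: 17 C7-bromomethyl β-keto ester
Product: 18 trans-fused seven-membered γ-keto ester (C9 ketone, C8 methylene, C7 CO2Me cis to C6 OTIPS)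
Conditions: Bu3SnH (1.3 equiv, syringe pump), AIBN (0.2 equiv), benzene (0.01 M), 80 °C
Reagents that add atoms: none
Why: Bu3Sn• abstracts bromine from 17, the primary radical adds 3-exo-trig to the C9 carbonyl, and the strained cyclopropyloxy radical reopens by β-scission of C7–C9 to the ester-stabilised C7 radical, so that C8 ends up between C9 and C7 and the six-membered ring becomes seven-membered. This is the Dowd–Beckwith ring expansion of 2-(halomethyl) β-keto esters. The only ring closure is the transient 3-exo-trig cyclopropane; the seven-membered ring arises by its fragmentation, and the regiochemistry is fixed because the bromomethyl group sits on C7 and reaches only the C9 carbonyl. C7 is set when Bu3SnH transfers hydrogen to the planar radical: allylic strain with the ester turns the C6 silyloxy group over one face, hydrogen enters anti to it, and the ester should end cis to OTIPS; both C7 epimers of 17 give the same radical. The step needs rearrangement to outrun direct reduction of the primary radical, which slow stannane addition at high dilution secures.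

Step 14
Reactants: 18 γ-keto ester
Product: 19 C9 ethylene ketal
Conditions: Me3SiOCH2CH2OSiMe3, Me3SiOTf (5 mol %), CH2Cl2, −78 → −20 °C; pyridine
Reagents that add atoms: 1,2-bis(trimethylsilyloxy)ethane, C[Si](C)(C)OCCO[Si](C)(C)C
Why: Noyori ketalisation masks the hindered C9 ketone at low temperature without touching the silyl ethers or the C7 stereocenter, so the organometallic steps that follow act only at C11.

Step 15
Reactants: 19 ketal ester
Product: 20 C11 Weinreb amide
Conditions: MeNH(OMe)·HCl, i-PrMgCl, THF, −20 → 0 °C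
Reagents that add atoms: N,O-dimethylhydroxylamine hydrochloride, CNOC.Cl
Why: Direct Weinreb amidation of a methyl ester with the magnesium amide is established for α-branched β-silyloxy esters and should proceed without C7 epimerisation at low temperature.

Step 16
Reactants: 20 Weinreb amide
Product: 21 C11 methyl ketone
Conditions: MeMgBr, THF, 0 °C; aq. NH4Cl
Reagents that add atoms: methylmagnesium bromide, C[Mg]Br
Why: In the Weinreb ketone synthesis the chelated tetrahedral intermediate stops at mono-addition and releases the ketone only on work-up, so C7 is not exposed to base as a ketone.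

Step 17
Reactants: 21 methyl ketone; 16 dibromomethane
Product: 22 C7 isopropenyl compound
Conditions: Zn, CH2Br2, TiCl4, THF/CH2Cl2, 0 °C → rt
Reagents that add atoms: none
Why: Takai–Lombardo methylenation is non-basic, so the enolisable ketone with its α-stereocenter and β-silyloxy group is methylenated without epimerisation or elimination.

Step 18
Reactants: 22 isopropenyl compound
Product: 24 (11R) primary alcohol (C12 CH2OH), via B-alkyl-9-BBN adduct 23 (not isolated)
Conditions: 9-BBN, THF, 0 → 40 °C; NaOH, H2O2, 0 °C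
Reagents that add atoms: hydrogen peroxide, OO
Why: Hydroboration–oxidation with 9-BBN selects the 1,1-disubstituted alkene over the trisubstituted ring alkene and puts boron on C12; C11 is set by 1,2-induction, because with C7–H eclipsing the alkene (allylic strain) the borane adds to the face away from the C6(OTIPS) branch, which should give (11R).

Step 19
Reactants: 24 primary alcohol
Product: 25 (11R) aldehyde (C12 CHO)
Conditions: Dess–Martin periodinane, NaHCO3, CH2Cl2, 0 °C → rt
Reagents that add atoms: none
Why: Buffered Dess–Martin oxidation gives the α-branched aldehyde without epimerising C11.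

Step 20
Reactants: 26 tert-butyldimethyl(prop-2-en-1-yloxy)silane
Product: 27 (Z)-tributyl[3-(tert-butyldimethylsilyloxy)prop-2-en-1-yl]stannane
Conditions: s-BuLi, THF/HMPA, −78 °C; Bu3SnCl
Reagents that add atoms: tributyltin chloride, CCCC[Sn](Cl)(CCCC)CCCC
Why: α-Lithiation of the allyl silyl ether gives the chelated (Z)-oxyallyl anion, which is stannylated at the γ-terminus; the bulky silyl group and low temperature suppress O-to-C silyl migration.

Step 21
Reactants: 25 aldehyde; 27 γ-silyloxyallylstannane
Product: 28 (11R,12S,13S) C12 alcohol with C13 OTBS and C14 vinyl group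
Conditions: BF3·OEt2, CH2Cl2, −78 °C; aq. NaHCO3
Reagents that add atoms: none
Why: Lewis-acid-promoted γ-oxyallylstannane addition goes through an open antiperiplanar transition state that gives the syn C12/C13 diol derivative, and attack on the aldehyde follows the Felkin–Anh model (C7 branch anti), so C12–O should be syn to the C11 methyl.

Step 22
Reactants: 28 homoallylic alcohol
Product: 29 triol (C10 CH2OH, C12 OH, C13 OH; C9 ketal and C6 OTIPS kept)
Conditions: HF·pyridine, pyridine, THF, 0 °C → rt
Reagents that add atoms: none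
Why: Buffered HF·pyridine cleaves the primary TIPS and the secondary allylic TBS ether much faster than the hindered secondary C6 TIPS ether and leaves the dioxolane intact (selective desilylation).

Step 23
Reactants: 29 triol
Product: 30 triacetate (C10 CH2OAc, C12 OAc, C13 OAc)
Conditions: Ac2O, DMAP, pyridine, CH2Cl2, rt
Reagents that add atoms: acetic anhydride, CC(=O)OC(C)=O
Why: DMAP-catalysed acetylation caps all three hydroxyls, so that no free C12/C13 diol remains to close onto C9 as a bicyclic ketal once the ketone is unmasked.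

Step 24
Reactants: 30 triacetate ketal
Product: 32 C10-methylene C9 ketone with C12 and C13 acetates, via β-acetoxymethyl ketone 31 (not isolated)
Conditions: p-TsOH·H2O (cat.), acetone/H2O, rt; then DBU, CH2Cl2, 0 °C
Reagents that add atoms: water, O
Why: Acid-catalysed ketal hydrolysis frees the C9 ketone and DBU then expels the β-acetoxy group (E1cB elimination), the standard route to an α-methylene ketone; C7 is not α to the ketone and is untouched.

Step 25
Reactants: 32 enone
Product: 33 (9R) allylic alcohol
Conditions: (S)-2-methyl-CBS-oxazaborolidine (20 mol %), catecholborane, toluene, −78 °C; MeOH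
Reagents that add atoms: none
Why: In this Corey–Bakshi–Shibata reduction the alkenyl carbon C10 acts as the large group and the C8 methylene as the small one, so the (S)-catalyst should deliver hydride to the face that gives (9R) by reagent control; catecholborane at −78 °C reduces 1,2 and leaves the alkenes alone.

Step 26
Reactants: 33 allylic alcohol
Product: 34 C9/C12/C13 triacetate (C6 OTIPS, C14 vinyl)
Conditions: Ac2O, DMAP, Et3N, CH2Cl2, 0 °C → rt
Reagents that add atoms: acetic anhydride, CC(=O)OC(C)=O
Why: Acetylation of the remaining secondary allylic alcohol is routine, and C6 stays silylated.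

Step 27
Reactants: 34 triacetate silyl ether
Product: 35 C6 alcohol triacetate with C14 vinyl group
Conditions: HF·pyridine (excess, unbuffered), THF, rt → 40 °C
Reagents that add atoms: none
Why: Forcing fluoride desilylation removes the hindered C6 TIPS ether in an acidic medium in which acetates neither migrate nor hydrolyse; it is done before the isobutenyl group makes the C13 acetate easy to ionise.

Step 28
Reactants: 35 vinyl triacetate; 36 2-methylbut-2-ene
Product: 37 CNP0194318.1 (1R,5S,6R,7S,9R,11R,12S,13S)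
Conditions: RuCl2(=CHPh)(PCy3)(H2IMes) (second-generation Grubbs catalyst, 5 mol %), 2-methylbut-2-ene (excess), CH2Cl2, 40 °C
Reagents that add atoms: none
Why: Olefin cross-metathesis with excess 2-methylbut-2-ene converts the monosubstituted vinyl group into the isobutenyl group, while the hindered 1,1-disubstituted and trisubstituted alkenes and the free hindered alcohol should not take part.

**Compound list**

1 | methyl 3-hydroxypropanoate | OCCC(=O)OC | starting material
2 | methyl 3-[(triisopropylsilyl)oxy]propanoate | COC(=O)CCO[Si](C(C)C)(C(C)C)C(C)C | intermediate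
3 | 1-methoxy-1-(trimethylsilyloxy)-3-(triisopropylsilyloxy)prop-1-ene (E/Z) | COC(=CCO[Si](C(C)C)(C(C)C)C(C)C)O[Si](C)(C)C | intermediate
4 | cyclopent-2-en-1-one | O=C1C=CCC1 | starting material
5 | methyl 2-[(1R)-3-(trimethylsilyloxy)cyclopent-2-en-1-yl]-3-(triisopropylsilyloxy)propanoate (C10 epimers) | COC(=O)C(CO[Si](C(C)C)(C(C)C)C(C)C)[C@@H]1CCC(O[Si](C)(C)C)=C1 | intermediate
6 | 3-[(tert-butyldimethylsilyl)oxy]propanal | O=CCCO[Si](C)(C)C(C)(C)C | starting material
7 | dibutylboron enolate of the C4 ketone (O–B at C4, C4=C5) | COC(=O)C(CO[Si](C(C)C)(C(C)C)C(C)C)[C@@H]1CCC(OB(CCCC)CCCC)=C1 | intermediate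
8 | cyclopentanone: C1 carries CH(CO2Me)CH2OTIPS, C5 carries CH(OH)CH2CH2OTBS; C1/C5 trans, C5/C6 anti | COC(=O)C(CO[Si](C(C)C)(C(C)C)C(C)C)[C@@H]1CCC(=O)[C@H]1[C@H](O)CCO[Si](C)(C)C(C)(C)C | intermediate
9 | C6 triisopropylsilyl ether of 8 | COC(=O)C(CO[Si](C(C)C)(C(C)C)C(C)C)[C@@H]1CCC(=O)[C@H]1[C@H](O[Si](C(C)C)(C(C)C)C(C)C)CCO[Si](C)(C)C(C)(C)C | intermediate
10 | C3=C4 enol triflate | COC(=O)C(CO[Si](C(C)C)(C(C)C)C(C)C)[C@@H]1CC=C(OS(=O)(=O)C(F)(F)F)[C@H]1[C@H](O[Si](C(C)C)(C(C)C)C(C)C)CCO[Si](C)(C)C(C)(C)C | intermediate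
11 | C4-methyl cyclopentene | COC(=O)C(CO[Si](C(C)C)(C(C)C)C(C)C)[C@@H]1CC=C(C)[C@H]1[C@H](O[Si](C(C)C)(C(C)C)C(C)C)CCO[Si](C)(C)C(C)(C)C | intermediate
12 | C11 primary alcohol | COC(=O)C(CO[Si](C(C)C)(C(C)C)C(C)C)[C@@H]1CC=C(C)[C@H]1[C@H](O[Si](C(C)C)(C(C)C)C(C)C)CCO | intermediate
13 | C11 carboxylic acid | COC(=O)C(CO[Si](C(C)C)(C(C)C)C(C)C)[C@@H]1CC=C(C)[C@H]1[C@H](O[Si](C(C)C)(C(C)C)C(C)C)CC(=O)O | intermediate
14 | dimethyl diester (C9 and C11 esters) | COC(=O)C(CO[Si](C(C)C)(C(C)C)C(C)C)[C@@H]1CC=C(C)[C@H]1[C@H](O[Si](C(C)C)(C(C)C)C(C)C)CC(=O)OC | intermediate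
15 | trans-fused bicyclic β-keto ester (six-membered ring: C9 ketone, C7 CO2Me, C6 OTIPS, C10 CH2OTIPS) | O=C1[C@@H](CO[Si](C(C)C)(C(C)C)C(C)C)[C@@H]2CC=C(C)[C@H]2[C@H](O[Si](C(C)C)(C(C)C)C(C)C)[C@H]1C(=O)OC | intermediate
16 | dibromomethane | BrCBr | starting material
17 | C7-bromomethyl β-keto ester (key-step precursor) | O=C1[C@@H](CO[Si](C(C)C)(C(C)C)C(C)C)[C@@H]2CC=C(C)[C@H]2[C@H](O[Si](C(C)C)(C(C)C)C(C)C)[C@]1(CBr)C(=O)OC | intermediate
18 | trans-fused seven-membered γ-keto ester (C9 ketone, C8 CH2, C7 CO2Me cis to C6 OTIPS) | O=C1C[C@@H](C(=O)OC)[C@@H](O[Si](C(C)C)(C(C)C)C(C)C)[C@@H]2C(C)=CC[C@H]2[C@@H]1CO[Si](C(C)C)(C(C)C)C(C)C | intermediate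
19 | C9 ethylene ketal of 18 | O1CCOC12C[C@@H](C(=O)OC)[C@@H](O[Si](C(C)C)(C(C)C)C(C)C)[C@@H]3C(C)=CC[C@H]3[C@@H]2CO[Si](C(C)C)(C(C)C)C(C)C | intermediate
20 | C11 N-methoxy-N-methylamide | O1CCOC12C[C@@H](C(=O)N(C)OC)[C@@H](O[Si](C(C)C)(C(C)C)C(C)C)[C@@H]3C(C)=CC[C@H]3[C@@H]2CO[Si](C(C)C)(C(C)C)C(C)C | intermediate
21 | C11 methyl ketone | O1CCOC12C[C@@H](C(C)=O)[C@@H](O[Si](C(C)C)(C(C)C)C(C)C)[C@@H]3C(C)=CC[C@H]3[C@@H]2CO[Si](C(C)C)(C(C)C)C(C)C | intermediate
22 | C7 isopropenyl compound | O1CCOC12C[C@@H](C(C)=C)[C@@H](O[Si](C(C)C)(C(C)C)C(C)C)[C@@H]3C(C)=CC[C@H]3[C@@H]2CO[Si](C(C)C)(C(C)C)C(C)C | intermediate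
23 | B-alkyl-9-BBN adduct (boron on C12) | O1CCOC12C[C@@H]([C@@H](C)CB4C5CCCC4CCC5)[C@@H](O[Si](C(C)C)(C(C)C)C(C)C)[C@@H]3C(C)=CC[C@H]3[C@@H]2CO[Si](C(C)C)(C(C)C)C(C)C | intermediate
24 | (11R) primary alcohol (C12 CH2OH) | O1CCOC12C[C@@H]([C@@H](C)CO)[C@@H](O[Si](C(C)C)(C(C)C)C(C)C)[C@@H]3C(C)=CC[C@H]3[C@@H]2CO[Si](C(C)C)(C(C)C)C(C)C | intermediate
25 | (11R) aldehyde (C12 CHO) | O1CCOC12C[C@@H]([C@@H](C)C=O)[C@@H](O[Si](C(C)C)(C(C)C)C(C)C)[C@@H]3C(C)=CC[C@H]3[C@@H]2CO[Si](C(C)C)(C(C)C)C(C)C | intermediate
26 | tert-butyldimethyl(prop-2-en-1-yloxy)silane | C=CCO[Si](C)(C)C(C)(C)C | starting material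
27 | (Z)-tributyl[3-(tert-butyldimethylsilyloxy)prop-2-en-1-yl]stannane | CCCC[Sn](CCCC)(CCCC)C/C=C\O[Si](C)(C)C(C)(C)C | intermediate
28 | (11R,12S,13S) C12 alcohol, C13 OTBS, C14 vinyl | O1CCOC12C[C@@H]([C@@H](C)[C@H](O)[C@H](C=C)O[Si](C)(C)C(C)(C)C)[C@@H](O[Si](C(C)C)(C(C)C)C(C)C)[C@@H]3C(C)=CC[C@H]3[C@@H]2CO[Si](C(C)C)(C(C)C)C(C)C | intermediate
29 | triol (C10 CH2OH, C12 OH, C13 OH) | O1CCOC12C[C@@H]([C@@H](C)[C@H](O)[C@H](C=C)O)[C@@H](O[Si](C(C)C)(C(C)C)C(C)C)[C@@H]3C(C)=CC[C@H]3[C@@H]2CO | intermediate
30 | triacetate of 29 | O1CCOC12C[C@@H]([C@@H](C)[C@H](OC(C)=O)[C@H](C=C)OC(C)=O)[C@@H](O[Si](C(C)C)(C(C)C)C(C)C)[C@@H]3C(C)=CC[C@H]3[C@@H]2COC(C)=O | intermediate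
31 | C9 ketone with C10 acetoxymethyl group | O=C1C[C@@H]([C@@H](C)[C@H](OC(C)=O)[C@H](C=C)OC(C)=O)[C@@H](O[Si](C(C)C)(C(C)C)C(C)C)[C@@H]2C(C)=CC[C@H]2[C@@H]1COC(C)=O | intermediate
32 | C10-methylene C9 ketone, C12/C13 diacetate | O=C1C[C@@H]([C@@H](C)[C@H](OC(C)=O)[C@H](C=C)OC(C)=O)[C@@H](O[Si](C(C)C)(C(C)C)C(C)C)[C@@H]2C(C)=CC[C@H]2C1=C | intermediate
33 | (9R) allylic alcohol | C=C1[C@H](O)C[C@@H]([C@@H](C)[C@H](OC(C)=O)[C@H](C=C)OC(C)=O)[C@@H](O[Si](C(C)C)(C(C)C)C(C)C)[C@@H]2C(C)=CC[C@@H]12 | intermediate
34 | C9/C12/C13 triacetate, C6 OTIPS, C14 vinyl | C=C1[C@H](OC(C)=O)C[C@@H]([C@@H](C)[C@H](OC(C)=O)[C@H](C=C)OC(C)=O)[C@@H](O[Si](C(C)C)(C(C)C)C(C)C)[C@@H]2C(C)=CC[C@@H]12 | intermediate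
35 | C6 alcohol triacetate, C14 vinyl | C=C1[C@H](OC(C)=O)C[C@@H]([C@@H](C)[C@H](OC(C)=O)[C@H](C=C)OC(C)=O)[C@@H](O)[C@@H]2C(C)=CC[C@@H]12 | intermediate
36 | 2-methylbut-2-ene | CC=C(C)C | starting material
37 | CNP0194318.1 | C=C1[C@H](OC(C)=O)C[C@@H]([C@@H](C)[C@H](OC(C)=O)[C@H](C=C(C)C)OC(C)=O)[C@@H](O)[C@@H]2C(C)=CC[C@@H]12 | target

**Step count and risks**

Total: 28 steps. Longest linear sequence: 27 steps (steps 1–19 and 21–28); step 20 is a one-step side branch.

Step 3, insufficient enantioselectivity or a sluggish catalytic cycle with the β-silyloxy ketene acetal. The fallback replaces catalyst control by substrate control and sets out from 3. Uncatalysed Mukaiyama–Michael addition (MeCN, 55 °C, or catalytic LiClO4) to commercial (S)-4-[(tert-butyldimethylsilyl)oxy]cyclopent-2-en-1-one in place of 4 should occur trans to the ring silyl ether and give the silyl enol ether F1. Si/B exchange with Bu2BOTf gives the boron enolate F2, and aldol with 6 gives the anti-aldol F3. TIPSOTf/2,6-lutidine gives the silyl ether F4, and DBU expels the ring silanol (E1cB) to the cyclopentenone F5. Conjugate reduction with LiBH(s-Bu)3 and trapping of the enolate with PhNTf2 returns to the route at enol triflate 10, one step later than the main line.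

Step 13, premature reduction of the primary radical before it rearranges, or incomplete facial selectivity in the hydrogen transfer at C7. The fallback makes the same skeletal change by an ionic path and sets out from 15. Et2Zn/CH2I2 (zinc carbenoid chain extension of β-keto esters) cyclopropanates the zinc enolate, the zinc cyclopropoxide fragments at C7–C9, and protonation of the resulting ester zinc enolate anti to the C6 silyl ether returns to the route at 18. No compound outside the list is made (F0).

Step 18, poor facial selectivity in the hydroboration, giving a C11 epimer mixture. The fallback uses reagent control and sets out from 21. Kinetic enolisation toward the methyl group (KN(SiMe3)2, PhNTf2) gives the enol triflate F6. Carbonylation (Pd(OAc)2, dppp, CO, MeOH, Et3N) gives the acrylate F7, and i-Bu2AlH gives the allylic alcohol F8. Hydrogenation with Ru(OAc)2(BINAP), the ligand antipode matched to (11R), reduces only the allylic alcohol double bond and returns to the route at alcohol 24.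

Further compounds
F1 | step 3 | silyl enol ether with ring C2 OTBS trans to the C1 chain | COC(=O)C(CO[Si](C(C)C)(C(C)C)C(C)C)[C@@H]1[C@@H](O[Si](C)(C)C(C)(C)C)CC(O[Si](C)(C)C)=C1
F2 | step 3 | dibutylboron enolate of F1 | COC(=O)C(CO[Si](C(C)C)(C(C)C)C(C)C)[C@@H]1[C@@H](O[Si](C)(C)C(C)(C)C)CC(OB(CCCC)CCCC)=C1
F3 | step 3 | anti-aldol of F2 with 6 | COC(=O)C(CO[Si](C(C)C)(C(C)C)C(C)C)[C@@H]1[C@@H](O[Si](C)(C)C(C)(C)C)CC(=O)[C@H]1[C@H](O)CCO[Si](C)(C)C(C)(C)C
F4 | step 3 | C6 triisopropylsilyl ether of F3 | COC(=O)C(CO[Si](C(C)C)(C(C)C)C(C)C)[C@@H]1[C@@H](O[Si](C)(C)C(C)(C)C)CC(=O)[C@H]1[C@H](O[Si](C(C)C)(C(C)C)C(C)C)CCO[Si](C)(C)C(C)(C)C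
F5 | step 3 | cyclopent-2-enone (C2=C3, C4 ketone) after loss of the ring silanol | COC(=O)C(CO[Si](C(C)C)(C(C)C)C(C)C)[C@@H]1C=CC(=O)[C@H]1[C@H](O[Si](C(C)C)(C(C)C)C(C)C)CCO[Si](C)(C)C(C)(C)C
F0 | step 13 | none | none
F6 | step 18 | C11 enol triflate of 21 | O1CCOC12C[C@@H](C(=C)OS(=O)(=O)C(F)(F)F)[C@@H](O[Si](C(C)C)(C(C)C)C(C)C)[C@@H]3C(C)=CC[C@H]3[C@@H]2CO[Si](C(C)C)(C(C)C)C(C)C
F7 | step 18 | methyl acrylate with C12 as ester carbon | O1CCOC12C[C@@H](C(=C)C(=O)OC)[C@@H](O[Si](C(C)C)(C(C)C)C(C)C)[C@@H]3C(C)=CC[C@H]3[C@@H]2CO[Si](C(C)C)(C(C)C)C(C)C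
F8 | step 18 | 2-substituted allylic alcohol (C12 CH2OH) | O1CCOC12C[C@@H](C(=C)CO)[C@@H](O[Si](C(C)C)(C(C)C)C(C)C)[C@@H]3C(C)=CC[C@H]3[C@@H]2CO[Si](C(C)C)(C(C)C)C(C)C
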